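The constants of this reaction are not given, so I read the one I need from the earlier runs.

| flask | substrate | reagent | temperature | remark | time |
|---|---|---|---|---|---|
| noon | 0.70 M | 1.3 equiv | 16 °C | run made earlier |  |
| autumn | 0.70 M | 1.3 equiv | 41 °C | run made earlier |  |
| Monday's | 1.4 M | 1.30 equiv | 35 °C |  | 2.0 h |
| Sunday's | 1.4 M | 1.30 equiv | 5 °C |  | 2.0 h |
| Wednesday's | 1.4 M | 1.30 equiv | 50 °C |  | 2.0 h |
| Friday's | 1.4 M | 1.30 equiv | 20 °C |  | 2.0 h |

noon run (percent of the substrate charged)

| time / h | target / % | substrate / % |
|---|---|---|
| 1.00 | 22.8 | 6.9 |
| 2.00 | 39.5 | 2.9 |
| 3.00 | 52.2 | 0 |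
| 4.00 | 56.9 | 1.2 |

autumn run (percent of the substrate charged)

| time / min | target / % | substrate / % |
|---|---|---|
| 25.0 | 54.6 | 1.6 |
| 50.0 | 54.7 | 0 |
| 80.0 | 54.1 | 0.9 |
| 90.0 | 54.0 | 1.6 |

(each reading ± 1 percentage point)

- a reading or a percentage of target counts all its forms, free or not
- a reading of substrate is of its free form alone

- the flask with the highest amount of target, in percent of the substrate charged ("all alike" if they lie within 1.5 percentage points) (Monday's / Sunday's / Wednesday's / Friday's / all alike)
- final target, as a percentage of the substrate charged, in Monday's
- final target, as a percentage of the substrate charged, in Sunday's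
- final target, as a percentage of the substrate charged, in Wednesday's
- final target, as a percentage of the substrate charged, in Friday's

In the noon run the substrate reading at 1.00 h is 6.9% and target is 22.8%, which leaves 70.3% of the charge in some uncounted form. Because that uncounted share is larger than target, I assume a slow last stage, the rate-limiting step, and treat target as climbing to a plateau with a gap that shrinks as exp(−kt). If the gap shrinks that way, each hour's gain shrinks by the same factor, and the plateau drops out of a ratio of gains.

The gains are 17 percentage points early and 4.7 points late, 2.00 h apart. Integrating the rate in this way gives a reading, with the scatter of the gains in it, of 0.634 /h. This is the first-order rate constant at which the gap closes in the noon run at 16 °C, my climb constant. Summing the gains still to come puts the plateau of the noon run, again as a reading, at 62.2%.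

The autumn run is already level at 25.0 min, so the gap then is at most about one scatter, 1 point. That puts its constant at 9.60 /h or more. I use this bound and let the constant grow by the same factor per degree. The flasks are twice as concentrated as these runs, and I assume the climb is unchanged, which the runs don't test.

Two extreme flasks are easy. If the climb were instant, each flask would end on its plateau, which I draw straight from 62.2% to the autumn level. If it had barely begun, target would be plateau times constant times time. On my reckoning a flask lies below both, at the plateau times one minus exp(−kt).

For Monday's the constant is 5.00 /h, the share done is >99.9%, and I expect 56.4%. For Wednesday's I also reckon the climb complete and expect 51.9%. For Friday's the constant 0.979 /h gives a share of 85.9% and so 52.4%. For Sunday's the constant 0.192 /h gives a share of 31.9% and so 20.9%.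

The forecast gives 56% for Monday's, 13% for Sunday's, 52% for Wednesday's and 47% for Friday's, which is lower than my figure; it names Monday's as highest and holds that the “yield therefore falls gently with temperature”.

The flasks give Monday's as highest, with Monday's at 58.5% above Friday's 54.4%, Wednesday's 47.0% and Sunday's 14.2%. The equations behind them are these:

    2 substrate → self-condensation product (k = 0.00140 /M/min, Ea = 60.0 kJ/mol)
    substrate + reagent → intermediate A (k = 0.0130 /M/min, Ea = 49.0 kJ/mol)
    intermediate C ⇌ target (K = 22.0, k = 0.00270 /min, Ea = 81.0 kJ/mol, ΔH = −46.0 kJ/mol)
    substrate + reagent → intermediate C (k = 0.0260 /M/min, Ea = 65.0 kJ/mol)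
    intermediate A ⇌ intermediate B (K = 0.730, k = 0.0300 /min, Ea = 95.0 kJ/mol, ΔH = −7.00 kJ/mol)
    substrate + target ⇌ idle adduct, settled at all times (K = 12.0 /M, ΔH = −43.0 kJ/mol)
    (constants at 5 °C)

Friday's target goes on from 54.4% to 63.4% after 20.0 h, so its share at 2.0 h measured against that later amount is 85.8%, and the climb constant carried to Friday's gave 85.9%. Carried to Sunday's, it gives the share 31.9% of the 58.8% that Sunday's holds after 20.0 h, which is 18.8%, and Sunday's holds 14.2% at 2.0 h.

All runs were generated by integration with constants of no real substance, noise included.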